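**Retrosynthetic overview**

- Feature: in ring C (O1–C2–C3–C3a–C7a) ring B sits on C2 and CH3 on C3, trans across the C2–C3 bond. This is the pattern an anti 1,2-addition across the C2=C3 bond of a benzofuran would leave.
- Key disconnection: C2–C1′ and C3–CH3 are cut together, back to 2-lithio-7-methoxybenzofuran, the ring B pinacol boronate and iodomethane. Boron stays on C2 and is later exchanged for H with retention.
- Periphery: the C5 propenyl group comes from C–H borylation of ring A at C5 and Suzuki coupling. The ring B boronate comes from silylation and C–H borylation of 2,3-dimethoxyphenol.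
- Ring order: no ring is built. Rings A and C arrive as 7-methoxybenzofuran (ring C is dearomatised in the key step) and ring B as the phenol.

Key step: step 3

Assumption: 7-methoxybenzofuran and (E)-1-bromopropene are bought as such; the enantiomer of the MandyPhos ligand that leads to the (2S,3S) series has to be found by trial, and both enantiomers are commercial.

**Step 1**
Reactants: 1 2,3-dimethoxyphenol
Product: 2 (2,3-dimethoxyphenoxy)triisopropylsilane
Conditions: TIPSCl, imidazole, DMF, rt
Reagents that add atoms: chlorotriisopropylsilane (TIPSCl), CC(C)[Si](Cl)(C(C)C)C(C)C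
Why: Imidazole-promoted O-silylation of a phenol; the TIPS ether should survive the aryllithium-derived ate complex and the palladium step, and the fluoride of step 4 removes it.

**Step 2**
Reactants: 2 (2,3-dimethoxyphenoxy)triisopropylsilane; 3 bis(pinacolato)diboron
Product: 4 2-[3,4-dimethoxy-5-(triisopropylsilyloxy)phenyl]-4,4,5,5-tetramethyl-1,3,2-dioxaborolane
Conditions: [Ir(OMe)(cod)]2 (1.5 mol%), 4,4′-di-tert-butyl-2,2′-bipyridine (3 mol%), B2pin2 (1.0 equiv), THF, 80 °C
Reagents that add atoms: bis(pinacolato)diboron 3, CC1(C)OB(OC1(C)C)B1OC(C)(C)C(C)(C)O1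
Why: Iridium-catalysed aromatic C–H borylation is sterically controlled, and C5 is the only C–H of 2 without an ortho substituent.

**Step 3**
Reactants: 5 7-methoxybenzofuran; 4 2-[3,4-dimethoxy-5-(triisopropylsilyloxy)phenyl]-4,4,5,5-tetramethyl-1,3,2-dioxaborolane; 6 iodomethane
Product: 9 (2S,3S)-2-[3,4-dimethoxy-5-(triisopropylsilyloxy)phenyl]-7-methoxy-3-methyl-2-(pinacolboryl)-2,3-dihydrobenzofuran, via 2-lithio-7-methoxybenzofuran 7 (not isolated), via lithium aryl(7-methoxybenzofuran-2-yl)pinacolatoborate 8 (not isolated)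
Conditions: n-BuLi (1.05 equiv), THF, −78 °C; 4 (1.0 equiv), −78 °C to rt; then Pd2(dba)3 (2.5 mol%), (Sp,Sp)-1,1′-bis(diphenylphosphino)-2,2′-bis[(R)-α-(dimethylamino)benzyl]ferrocene (MandyPhos, 6 mol%), NaOTf (2 equiv), MeI (1.5 equiv, added over 4 h), THF, rt to 40 °C, sealed vessel
Reagents that add atoms: iodomethane 6, CI
Why: Proposed new method: MeI adds oxidatively to the zerovalent palladium–bisphosphine complex, the resulting methylpalladium (divalent palladium) binds the C2–C3 π bond of ate complex 8 from one face, ring B shifts from boron to C2 anti to the metal, and the C3-bound alkyl(methyl)palladium, which has no β-hydrogen to lose (C2 is fully substituted, C3a is aromatic), reductively eliminates the C3–CH3 bond with retention. The closest known reactions are palladium-catalysed enantioselective conjunctive cross-couplings of alkenylboron ate complexes, in which an organopalladium electrophile triggers the 1,2-metallate shift, and dearomative three-component couplings of 2-lithiated indoles with boronic esters and allylic electrophiles; a methyl electrophile on a benzofuran ate complex has not been shown. No ring is closed: ring C comes from 5 and only gives up its aromaticity. C3 is set by the face of the benzofuran on which the chiral ligand places palladium, and C2 follows from it because the shift is anti-periplanar to the forming C3–Pd bond, so ring B and methyl end up trans and boron cis to methyl. C3 and not C2 takes the electrophile because the borate on C2 and O1 make C3 the nucleophilic terminus of an enol ether. The catalysed path has to outrun direct methylation of 8 by MeI (racemic) and boron-to-palladium transmetallation (methyl–aryl Suzuki coupling); slow addition of MeI, NaOTf to keep iodide off palladium and the wide-bite-angle ligand are chosen for this.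

**Step 4**
Reactants: 9 (2S,3S)-2-[3,4-dimethoxy-5-(triisopropylsilyloxy)phenyl]-7-methoxy-3-methyl-2-(pinacolboryl)-2,3-dihydrobenzofuran
Product: 10 5-[(2S,3S)-7-methoxy-3-methyl-2,3-dihydro-1-benzofuran-2-yl]-2,3-dimethoxyphenol
Conditions: TBAF·3H2O (4 equiv), toluene, 45 °C; aq. NH4Cl work-up
Reagents that add atoms: none
Why: Fluoride-promoted protodeboronation of a tertiary benzylic boronic ester, in which water protonates the fluoroborate from the front side so that H takes the place of boron with retention (ring B stays trans to CH3), while the same fluoride cleaves the aryl silyl ether.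

**Step 5**
Reactants: 10 5-[(2S,3S)-7-methoxy-3-methyl-2,3-dihydro-1-benzofuran-2-yl]-2,3-dimethoxyphenol; 3 bis(pinacolato)diboron
Product: 13 5-[(2S,3S)-7-methoxy-3-methyl-5-(4,4,5,5-tetramethyl-1,3,2-dioxaborolan-2-yl)-2,3-dihydro-1-benzofuran-2-yl]-2,3-dimethoxyphenol, via aryl pinacol borate 11 (not isolated), via C5-borylated aryl pinacol borate 12 (not isolated)
Conditions: [Ir(OMe)(cod)]2 (2 mol%), 4,4′-di-tert-butyl-2,2′-bipyridine (4 mol%), HBpin (1.2 equiv), THF, rt; then B2pin2 (1.0 equiv), 70 °C; aqueous MeOH work-up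
Reagents that add atoms: bis(pinacolato)diboron 3, CC1(C)OB(OC1(C)C)B1OC(C)(C)C(C)(C)O1; pinacolborane, [H]B1OC(C)(C)C(C)(C)O1 (its boron sits on the phenol oxygen in 11 and 12 and is lost on work-up)
Why: Iridium-catalysed C–H borylation after masking the phenol in the flask as its pinacol borate; C5 of ring A is the only aromatic C–H with no ortho substituent (C4 and C6 have one, C2′ and C6′ two), so steric control should place boron there.

**Step 6**
Reactants: 13 5-[(2S,3S)-7-methoxy-3-methyl-5-(4,4,5,5-tetramethyl-1,3,2-dioxaborolan-2-yl)-2,3-dihydro-1-benzofuran-2-yl]-2,3-dimethoxyphenol; 14 (E)-1-bromoprop-1-ene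
Product: 15 5-[(2S,3S)-7-methoxy-3-methyl-5-[(E)-prop-1-enyl]-2,3-dihydro-1-benzofuran-2-yl]-2,3-dimethoxyphenol (CNP0299956.1)
Conditions: Pd(dppf)Cl2 (5 mol%), K3PO4 (3 equiv), 14 (3 equiv), 1,4-dioxane/H2O (5:1), 60 °C, sealed tube
Reagents that add atoms: (E)-1-bromoprop-1-ene 14, C/C=C/Br
Why: Suzuki–Miyaura coupling of an aryl pinacol boronate with an alkenyl bromide proceeds with retention of the alkene geometry and tolerates the free phenol; neither stereocentre is touched.

**Compound list**

1 | 2,3-dimethoxyphenol | COc1cccc(O)c1OC | starting material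
2 | (2,3-dimethoxyphenoxy)triisopropylsilane | COc1cccc(O[Si](C(C)C)(C(C)C)C(C)C)c1OC | intermediate
3 | bis(pinacolato)diboron | CC1(C)OB(OC1(C)C)B1OC(C)(C)C(C)(C)O1 | starting material
4 | 2-[3,4-dimethoxy-5-(triisopropylsilyloxy)phenyl]-4,4,5,5-tetramethyl-1,3,2-dioxaborolane | CC1(C)OB(OC1(C)C)c1cc(O[Si](C(C)C)(C(C)C)C(C)C)c(OC)c(OC)c1 | intermediate
5 | 7-methoxybenzofuran | COc1cccc2ccoc12 | starting material
6 | iodomethane | CI | starting material
7 | 2-lithio-7-methoxybenzofuran | COc1cccc2cc([Li])oc12 | intermediate (not isolated)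
8 | lithium [3,4-dimethoxy-5-(triisopropylsilyloxy)phenyl](7-methoxybenzofuran-2-yl)(pinacolato)borate | [Li+].COc1cccc2cc(oc12)[B-]1(OC(C)(C)C(C)(C)O1)c1cc(O[Si](C(C)C)(C(C)C)C(C)C)c(OC)c(OC)c1 | intermediate (not isolated)
9 | (2S,3S)-2-[3,4-dimethoxy-5-(triisopropylsilyloxy)phenyl]-7-methoxy-3-methyl-2-(pinacolboryl)-2,3-dihydrobenzofuran; ring B and CH3 trans, boron and CH3 cis | c1cc(OC)c2c(c1)[C@H](C)[C@@](B1OC(C)(C)C(C)(C)O1)(c1cc(O[Si](C(C)C)(C(C)C)C(C)C)c(OC)c(OC)c1)O2 | intermediate
10 | 5-[(2S,3S)-7-methoxy-3-methyl-2,3-dihydro-1-benzofuran-2-yl]-2,3-dimethoxyphenol | c1cc(OC)c2c(c1)[C@H](C)[C@@H](c1cc(O)c(OC)c(OC)c1)O2 | intermediate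
11 | 2-{5-[(2S,3S)-7-methoxy-3-methyl-2,3-dihydro-1-benzofuran-2-yl]-2,3-dimethoxyphenoxy}-4,4,5,5-tetramethyl-1,3,2-dioxaborolane | c1cc(OC)c2c(c1)[C@H](C)[C@@H](c1cc(OB3OC(C)(C)C(C)(C)O3)c(OC)c(OC)c1)O2 | intermediate (not isolated)
12 | 11 carrying a pinacolboryl group on C5 of ring A | CC1(C)OB(OC1(C)C)c1cc(OC)c2c(c1)[C@H](C)[C@@H](c1cc(OB3OC(C)(C)C(C)(C)O3)c(OC)c(OC)c1)O2 | intermediate (not isolated)
13 | 5-[(2S,3S)-7-methoxy-3-methyl-5-(4,4,5,5-tetramethyl-1,3,2-dioxaborolan-2-yl)-2,3-dihydro-1-benzofuran-2-yl]-2,3-dimethoxyphenol | CC1(C)OB(OC1(C)C)c1cc(OC)c2c(c1)[C@H](C)[C@@H](c1cc(O)c(OC)c(OC)c1)O2 | intermediate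
14 | (E)-1-bromoprop-1-ene | C/C=C/Br | starting material
15 | 5-[(2S,3S)-7-methoxy-3-methyl-5-[(E)-prop-1-enyl]-2,3-dihydro-1-benzofuran-2-yl]-2,3-dimethoxyphenol | C/C=C/c1cc(OC)c2c(c1)[C@H](C)[C@@H](c1cc(O)c(OC)c(OC)c1)O2 | target

**Step count**

Total: 6 steps. Longest linear sequence: 6 steps (1 → 2 → 4 → 9 → 10 → 13 → 15).

**Steps most likely to fail**

1. Step 3 (proposed new method). Several processes could undermine it:
   - MeI may methylate C3 of the ate complex without the metal, which lowers the enantiomeric purity.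
   - An aryl group may pass from boron to palladium and give methyl–aryl coupling.
   - Reductive elimination between two sp3 carbons may be slow, or iodide may block the site at which the alkene binds.
   - The ligand may discriminate poorly between the two faces of the benzofuran.

   Fallback by known chemistry, setting out from 4 and 14 and coming back at 10. Suzuki–Miyaura coupling of 4 with 14 (Pd(dppf)Cl2, K3PO4, dioxane/H2O) should give triisopropyl{2,3-dimethoxy-5-[(E)-prop-1-enyl]phenoxy}silane F1. Commercial 2-amino-6-methoxyphenol (COc1cccc(N)c1O) is diazotised with NOBF4 in MeCN at 0 °C to 2-hydroxy-3-methoxybenzenediazonium tetrafluoroborate F2, and F1 and Pd2(dba)3 are added. Heck–Matsuda oxyarylation then places the aryl group on the methyl-bearing alkene carbon and the phenol oxygen on the benzylic carbon. This closes ring C through the C3–C3a and C2–O bonds and should give the racemic trans silyl ether F3. TBAF gives the racemic phenol F4, and preparative HPLC on a chiral stationary phase separates 10 from its enantiomer.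

2. Step 4. The C2–B bond may break to a free benzylic carbanion that is protonated anti to the C3 methyl group, which would erode the trans relationship. The fluoroborate may also expel the aryloxide O1 and open ring C.

   Fallback setting out from 9 and coming back at 10. Oxidation of the C2–B bond (NaBO3·4H2O, THF/H2O, 0 °C) gives a hemiketal that opens to the hydroxy ketone F5, with C3 kept by working cold and briefly. NaBH4 in MeOH at −20 °C should give the diol F6 as both carbinol epimers. Catalytic (+)-camphor-10-sulfonic acid in CH2Cl2 at 0 °C ionises the benzylic alcohol, helped by the para-methoxy group of ring B, and the phenol closes ring C. The C3 methyl group steers ring B to the opposite face under kinetic and thermodynamic control, giving the trans silyl ether F7. TBAF then gives 10.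

3. Step 5. The O-boryl group on ring B may direct borylation to C2′, C4 or C6 may be borylated alongside C5, or the electron-rich ring A may react sluggishly.

   Fallback setting out from 9 and coming back at 15. The C–H borylation is run on 9 itself, which has no free phenol and whose only unhindered C–H is C5, to give the bis-boronate F8. Its aryl boronate is coupled with 14 under the conditions of step 6 to give the propenyl boronate F9; the tertiary alkyl boronate on C2 does not transmetallate. TBAF·3H2O as in step 4 then replaces boron on C2 by hydrogen with retention and removes the silyl group in the same operation, giving 15.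

**Further compounds**

F1 | step 3 | triisopropyl{2,3-dimethoxy-5-[(E)-prop-1-enyl]phenoxy}silane | C/C=C/c1cc(O[Si](C(C)C)(C(C)C)C(C)C)c(OC)c(OC)c1
F2 | step 3 | 2-hydroxy-3-methoxybenzenediazonium tetrafluoroborate | COc1cccc([N+]#N)c1O.F[B-](F)(F)F
F3 | step 3 | racemic trans-2-[3,4-dimethoxy-5-(triisopropylsilyloxy)phenyl]-7-methoxy-3-methyl-2,3-dihydrobenzofuran (both enantiomers written) | c1cc(OC)c2c(c1)[C@H](C)[C@@H](c1cc(O[Si](C(C)C)(C(C)C)C(C)C)c(OC)c(OC)c1)O2.c1cc(OC)c2c(c1)[C@@H](C)[C@H](c1cc(O[Si](C(C)C)(C(C)C)C(C)C)c(OC)c(OC)c1)O2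
F4 | step 3 | racemic trans-5-(7-methoxy-3-methyl-2,3-dihydro-1-benzofuran-2-yl)-2,3-dimethoxyphenol (both enantiomers written) | c1cc(OC)c2c(c1)[C@H](C)[C@@H](c1cc(O)c(OC)c(OC)c1)O2.c1cc(OC)c2c(c1)[C@@H](C)[C@H](c1cc(O)c(OC)c(OC)c1)O2
F5 | step 4 | (2S)-1-[3,4-dimethoxy-5-(triisopropylsilyloxy)phenyl]-2-(2-hydroxy-3-methoxyphenyl)propan-1-one | COc1cccc(c1O)[C@H](C)C(=O)c1cc(O[Si](C(C)C)(C(C)C)C(C)C)c(OC)c(OC)c1
F6 | step 4 | (2S)-1-[3,4-dimethoxy-5-(triisopropylsilyloxy)phenyl]-2-(2-hydroxy-3-methoxyphenyl)propan-1-ol, both epimers at C1 | COc1cccc(c1O)[C@H](C)C(O)c1cc(O[Si](C(C)C)(C(C)C)C(C)C)c(OC)c(OC)c1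
F7 | step 4 | (2S,3S)-2-[3,4-dimethoxy-5-(triisopropylsilyloxy)phenyl]-7-methoxy-3-methyl-2,3-dihydrobenzofuran | c1cc(OC)c2c(c1)[C@H](C)[C@@H](c1cc(O[Si](C(C)C)(C(C)C)C(C)C)c(OC)c(OC)c1)O2
F8 | step 5 | (2S,3S)-2-[3,4-dimethoxy-5-(triisopropylsilyloxy)phenyl]-7-methoxy-3-methyl-2,5-bis(pinacolboryl)-2,3-dihydrobenzofuran | CC1(C)OB(OC1(C)C)c1cc(OC)c2c(c1)[C@H](C)[C@@](B1OC(C)(C)C(C)(C)O1)(c1cc(O[Si](C(C)C)(C(C)C)C(C)C)c(OC)c(OC)c1)O2
F9 | step 5 | (2S,3S)-2-[3,4-dimethoxy-5-(triisopropylsilyloxy)phenyl]-7-methoxy-3-methyl-2-(pinacolboryl)-5-[(E)-prop-1-enyl]-2,3-dihydrobenzofuran | C/C=C/c1cc(OC)c2c(c1)[C@H](C)[C@@](B1OC(C)(C)C(C)(C)O1)(c1cc(O[Si](C(C)C)(C(C)C)C(C)C)c(OC)c(OC)c1)O2
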